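## Retrosynthetic overview

- The target ⇐ the (2R,3R)-5-formyl dihydrobenzofuran: the (E)-propenyl group is made last from the aldehyde, so no acid-sensitive propenylphenol is carried through the route.
- Key disconnection O1–C2: the aldehyde ⇐ an achiral o-hydroxy-α-methylstilbene by catalytic asymmetric hydroalkoxylation. This C–O bond closes the dihydrofuran ring and sets C2 and C3 in one event.
- Stilbene ⇐ O-pivaloyl-5-iodovanillin + 4-propenylsyringol by a Heck reaction (C3–C3a bond), with the pivalate removed in the same pot.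
- Ring order: ring A (from 5-iodovanillin) and ring B (from 4-propenylsyringol) are bought intact; the dihydrofuran ring is the only ring formed, in step 3.

Step 3 is written for the acid enantiomer that gives (2R,3R)-7. Assumption: the iridium ligand enantiomer named in the step 3 fallback is taken to give the (2R,3R) series; if the first run gives the mirror image, the enantiomeric catalyst is used.

## Route

Step 1
Reactants: 1 5-iodovanillin (4-hydroxy-3-iodo-5-methoxybenzaldehyde)
Product: 2 4-formyl-2-iodo-6-methoxyphenyl 2,2-dimethylpropanoate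
Conditions: PivCl (1.2 equiv), Et3N (1.5 equiv), DMAP (5 mol %), CH2Cl2, 0 °C to rt
Reagents that add atoms: pivaloyl chloride, CC(C)(C)C(=O)Cl
Why: DMAP-catalysed O-acylation of the phenol; the hindered, non-migrating pivalate masks the ring A oxygen so that it cannot trap the benzyl-palladium or quinone methide species of step 2 and give racemic dihydrobenzofuran.

Step 2
Reactants: 2 4-formyl-2-iodo-6-methoxyphenyl 2,2-dimethylpropanoate; 3 (E)-2,6-dimethoxy-4-(prop-1-en-1-yl)phenol (4-propenylsyringol, 1.5 equiv)
Product: 5 4-hydroxy-3-[(1E)-1-(4-hydroxy-3,5-dimethoxyphenyl)prop-1-en-2-yl]-5-methoxybenzaldehyde, via pivalate-protected stilbene 4 (not isolated)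
Conditions: Pd(OAc)2 (5 mol %), Bu4NCl (1 equiv), NaHCO3 (2.5 equiv), DMF, 85 °C, N2; then MeOH, K2CO3 (1.5 equiv), 40 °C; aq. NH4Cl work-up
Reagents that add atoms: none
Why: Jeffery-type Mizoroki–Heck reaction in which the aryl group adds to the methyl-bearing alkene carbon (palladium on the benzylic carbon) and the single β-hydrogen gives trisubstituted stilbene 4, followed by base-mediated methanolysis (transesterification) of the activated aryl pivalate; no stereocentre is formed, and alkene geometry does not matter because step 3 passes through a common cation.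

Step 3
Reactants: 5 4-hydroxy-3-[(1E)-1-(4-hydroxy-3,5-dimethoxyphenyl)prop-1-en-2-yl]-5-methoxybenzaldehyde
Product: 7 (2R,3R)-2-(4-hydroxy-3,5-dimethoxyphenyl)-7-methoxy-3-methyl-2,3-dihydro-1-benzofuran-5-carbaldehyde, via p-quinone methide 6 (not isolated)
Conditions: the appropriate enantiomer of 3,3'-bis(2,4,6-triisopropylphenyl)-1,1'-binaphthyl-2,2'-diyl N-triflylphosphoramide (10 mol %), CH2Cl2 (0.02 M), 4 Å MS, −30 °C, 48 h
Reagents that add atoms: none
Why: Proposed new method: the chiral acid protonates C3 of the stilbene, the only site that gives a para-hydroxy-stabilised benzylic cation (O-protonated p-quinone methide 6, ion-paired with the chiral phosphoramide anion); the C3-epimeric ion pairs are expected to interconvert through 5 faster than the formyl-deactivated ring A phenol closes, so the catalyst selects under Curtin–Hammett control the trans (2R,3R) 5-exo oxa-1,6-addition that forms O1–C2 and fixes C2 and C3 together, trans also being the thermodynamic ring isomer; the closest known reaction types are chiral-phosphoric-acid-catalysed enantioselective 1,6-additions to p-quinone methides generated in situ and Brønsted-acid-catalysed asymmetric intramolecular hydroalkoxylation of alkenes, neither shown for an internal stilbene nor for setting two stereocentres through a dynamic quinone methide.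

Step 4
Reactants: 7 (2R,3R)-2-(4-hydroxy-3,5-dimethoxyphenyl)-7-methoxy-3-methyl-2,3-dihydro-1-benzofuran-5-carbaldehyde
Product: 8 4-[(2R,3R)-7-methoxy-3-methyl-5-[(1E)-prop-1-en-1-yl]-2,3-dihydro-1-benzofuran-2-yl]-2,6-dimethoxyphenol
Conditions: CH3CHI2 (2.5 equiv), CrCl2 (10 equiv), THF, rt
Reagents that add atoms: 1,1-diiodoethane, CC(I)I
Why: Takai–Utimoto ethylidenation, in which the geminal dichromium reagent formed from CH3CHI2 and divalent chromium adds to the aldehyde and eliminates to the (E)-propenyl group (E:Z typically at least 95:5) under non-basic conditions, so the benzylic C2–O bond and both stereocentres are untouched.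

## Compound list

1 | 5-iodovanillin (4-hydroxy-3-iodo-5-methoxybenzaldehyde) | O=Cc1cc(I)c(O)c(OC)c1 | starting material
2 | 4-formyl-2-iodo-6-methoxyphenyl 2,2-dimethylpropanoate | CC(C)(C)C(=O)Oc1c(I)cc(C=O)cc1OC | intermediate
3 | (E)-2,6-dimethoxy-4-(prop-1-en-1-yl)phenol | C/C=C/c1cc(OC)c(O)c(OC)c1 | starting material
4 | 4-formyl-2-[(1E)-1-(4-hydroxy-3,5-dimethoxyphenyl)prop-1-en-2-yl]-6-methoxyphenyl 2,2-dimethylpropanoate | CC(C)(C)C(=O)Oc1c(OC)cc(C=O)cc1/C(C)=C/c1cc(OC)c(O)c(OC)c1 | intermediate (not isolated)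
5 | 4-hydroxy-3-[(1E)-1-(4-hydroxy-3,5-dimethoxyphenyl)prop-1-en-2-yl]-5-methoxybenzaldehyde | O=Cc1cc(OC)c(O)c(c1)/C(C)=C/c1cc(OC)c(O)c(OC)c1 | intermediate
6 | 4-hydroxy-3-[(2S)-1-(3,5-dimethoxy-4-oxocyclohexa-2,5-dien-1-ylidene)propan-2-yl]-5-methoxybenzaldehyde (the C3 epimer that closes to 7; its mirror image equilibrates through 5) | O=Cc1cc(OC)c(O)c(c1)[C@@H](C)C=C1C=C(OC)C(=O)C(OC)=C1 | intermediate (not isolated)
7 | (2R,3R)-2-(4-hydroxy-3,5-dimethoxyphenyl)-7-methoxy-3-methyl-2,3-dihydro-1-benzofuran-5-carbaldehyde | O=Cc1cc(OC)c2c(c1)[C@@H](C)[C@H](c1cc(OC)c(O)c(OC)c1)O2 | intermediate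
8 | 4-[(2R,3R)-7-methoxy-3-methyl-5-[(1E)-prop-1-en-1-yl]-2,3-dihydro-1-benzofuran-2-yl]-2,6-dimethoxyphenol | C/C=C/c1cc(OC)c2c(c1)[C@@H](C)[C@H](c1cc(OC)c(O)c(OC)c1)O2 | target

## Step count and risks

Total step count: 4. Longest linear sequence: 4 (1 → 2 → 5 → 7 → 8).

**Step 3 (the proposed new cyclisation).** Risks are no turnover, a racemic background reaction, insufficient selectivity, or slow erosion through re-opening of the ring. The fallback uses known chemistry and still closes the ring through the O1–C2 bond. It sets out from 4 and comes back at 7.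
- Step 2 is stopped before the methanol stage and 4 is isolated and crystallised to the pure E isomer.
- Iridium-catalysed asymmetric hydrogenation of this α-methylstilbene ([Ir(cod)((R)-tBu-PHOX)]BArF 2 mol %, H2 50 bar, CH2Cl2, rt) gives 4-formyl-2-[(2S)-1-(4-hydroxy-3,5-dimethoxyphenyl)propan-2-yl]-6-methoxyphenyl 2,2-dimethylpropanoate F3.
- K2CO3/MeOH then gives 4-hydroxy-3-[(2S)-1-(4-hydroxy-3,5-dimethoxyphenyl)propan-2-yl]-5-methoxybenzaldehyde F4.
- Ag2O (CH2Cl2, rt) oxidises only the electron-rich 4-alkyl-2,6-dimethoxyphenol to p-quinone methide 6, now configurationally fixed at C3. The ring A phenol traps it intramolecularly to give trans-7; a trace of acid equilibrates any cis isomer at C2 only.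

**Step 2 (Heck coupling of an internal, electron-rich alkene).** Risks are arylation at the benzylic carbon (1,1-diaryl isomer), side reactions of the free syringyl phenol through its quinone methide, and a modest yield. The fallback sets out from 1 and comes back at 5.
- Copper-free Sonogashira coupling of commercial 4-bromo-2,6-dimethoxyphenol with propyne (PdCl2(MeCN)2, XPhos, Cs2CO3, MeCN, 70 °C) gives 2,6-dimethoxy-4-(prop-1-yn-1-yl)phenol F1.
- Copper-catalysed syn-hydroboration (CuCl, Xantphos, NaOtBu 1.2 equiv, B2pin2, MeOH, THF, rt), which places boron on the methyl-bearing carbon of aryl–alkyl alkynes, gives 2,6-dimethoxy-4-[(1Z)-2-(4,4,5,5-tetramethyl-1,3,2-dioxaborolan-2-yl)prop-1-en-1-yl]phenol F2.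
- Suzuki–Miyaura coupling of F2 with unprotected 1 (PdCl2(dppf), K2CO3, dioxane/H2O, 80 °C) gives 5 as the pure E isomer. No benzyl-palladium species is formed, so neither the pivalate nor the regiochemical question arises.

**Step 4 (Takai–Utimoto ethylidenation beside a free phenol).** Risks are that the acidic OH consumes organochromium reagent and that a few percent of Z isomer is hard to remove. The fallback sets out from 7 and comes back at 8.
- Wittig olefination with ethylidenetriphenylphosphorane (EtPPh3Br, KHMDS, 3 equiv, THF, −78 to 0 °C, kept cold so the phenoxide does not open the ring) gives mainly 4-[(2R,3R)-7-methoxy-3-methyl-5-[(1Z)-prop-1-en-1-yl]-2,3-dihydro-1-benzofuran-2-yl]-2,6-dimethoxyphenol F5.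
- PdCl2(MeCN)2 (5 mol %, CH2Cl2, rt) isomerises Z to E to give 8.

## Further compounds

F1 | step 2 | 2,6-dimethoxy-4-(prop-1-yn-1-yl)phenol | CC#Cc1cc(OC)c(O)c(OC)c1
F2 | step 2 | 2,6-dimethoxy-4-[(1Z)-2-(4,4,5,5-tetramethyl-1,3,2-dioxaborolan-2-yl)prop-1-en-1-yl]phenol | C/C(B1OC(C)(C)C(C)(C)O1)=C\c1cc(OC)c(O)c(OC)c1
F3 | step 3 | 4-formyl-2-[(2S)-1-(4-hydroxy-3,5-dimethoxyphenyl)propan-2-yl]-6-methoxyphenyl 2,2-dimethylpropanoate | CC(C)(C)C(=O)Oc1c(OC)cc(C=O)cc1[C@@H](C)Cc1cc(OC)c(O)c(OC)c1
F4 | step 3 | 4-hydroxy-3-[(2S)-1-(4-hydroxy-3,5-dimethoxyphenyl)propan-2-yl]-5-methoxybenzaldehyde | O=Cc1cc(OC)c(O)c(c1)[C@@H](C)Cc1cc(OC)c(O)c(OC)c1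
F5 | step 4 | 4-[(2R,3R)-7-methoxy-3-methyl-5-[(1Z)-prop-1-en-1-yl]-2,3-dihydro-1-benzofuran-2-yl]-2,6-dimethoxyphenol | C/C=C\c1cc(OC)c2c(c1)[C@@H](C)[C@H](c1cc(OC)c(O)c(OC)c1)O2
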